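The route rests on one disconnection: the C7–O bond of ring B. The quaternary ether carbon C7, with its methyl group and its bond to the oxygen on C11, is the Markovnikov hydroalkoxylation product of a C7 methylidene that links ring A (C6) to the C8 carbinol. A single cobalt-hydride step adds hydrogen to the exocyclic CH2, lets the C11 tertiary hydroxyl capture C7, closes ring B and sets C7. Its precursor is a seco bromohydrin: a cis-acetoxy methylcyclohexene (ring A, from an Evans aldol and ring-closing metathesis) joined through the C7 methylidene to a C8 silyl ether, a C10 bromide taken from L-aspartic acid and a C11 tertiary alcohol. Ring A is halogenated afterwards.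

Key step: step 16

Atom labels: ring A carbons are C1 (acetoxy), C2, C3 (methyl, chlorine), C4 (bromine), C5, C6; ring B carbons are C7 (methyl, bonded to C6), C8 (hydroxyl), C9, C10 (bromine), C11 (gem-dimethyl), with the ring oxygen between C7 and C11. "Upper face" of ring A is the face opposite to the C1 acetate and the C6 substituent.

Assumption: in the two ligand-controlled steps (14 and 16) the ligand antipode matched to the substrate is fixed in a small trial; the antipode written for step 14 is the one expected and both antipodes of each ligand are available.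

Step 1
Reactants: 1 (S)-4-benzyloxazolidin-2-one; 2 pent-4-enoyl chloride
Product: 3 (S)-4-benzyl-3-(pent-4-enoyl)oxazolidin-2-one
Conditions: n-BuLi, THF, −78 °C; then 2, −78 → 0 °C
Reagents that add atoms: none
Why: N-acylation of the lithiated oxazolidinone by the acid chloride is the standard preparation of an Evans imide and creates no stereocentre.

Step 2
Reactants: 4 3-methylbut-3-en-1-ol
Product: 5 3-methylbut-3-enal
Conditions: Dess–Martin periodinane, NaHCO3, CH2Cl2, 0 °C → rt; filtered and used at once as a cold solution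
Reagents that add atoms: none
Why: Dess–Martin oxidation under buffered, amine-free conditions should deliver the β,γ-unsaturated aldehyde without shifting the double bond into conjugation.

Step 3
Reactants: 3 (S)-4-benzyl-3-(pent-4-enoyl)oxazolidin-2-one; 5 3-methylbut-3-enal
Product: 7 (S)-4-benzyl-3-[(2S,3R)-3-hydroxy-5-methyl-2-(prop-2-en-1-yl)hex-5-enoyl]oxazolidin-2-one, via Z-dibutylboron enolate 6 (not isolated)
Conditions: Bu2BOTf, iPr2NEt, CH2Cl2, −78 → 0 °C; 5, −78 → 0 °C; then pH 7 buffer, MeOH, 30% H2O2, 0 °C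
Reagents that add atoms: none
Why: Evans syn aldol reaction in which the Z-boron enolate reacts through a closed chair transition state on the enolate face remote from the benzyl group, which sets C6 (2S of the acyl chain) and C1 (3R) as the syn pair.

Step 4
Reactants: 7 (S)-4-benzyl-3-[(2S,3R)-3-hydroxy-5-methyl-2-(prop-2-en-1-yl)hex-5-enoyl]oxazolidin-2-one
Product: 8 (S)-4-benzyl-3-[(1S,6R)-6-hydroxy-4-methylcyclohex-3-ene-1-carbonyl]oxazolidin-2-one
Conditions: second-generation Grubbs catalyst [RuCl2(H2IMes)(PCy3)(=CHPh)] (3 mol %), CH2Cl2, 40 °C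
Reagents that add atoms: none
Why: Ring-closing metathesis between the monosubstituted and the 1,1-disubstituted alkene closes six-membered ring A with its trisubstituted C3=C4 bond, driven by loss of ethene, and turns the syn aldol pair into the cis C1–O/C6–C relationship.

Step 5
Reactants: 8 (S)-4-benzyl-3-[(1S,6R)-6-hydroxy-4-methylcyclohex-3-ene-1-carbonyl]oxazolidin-2-one
Product: 9 (1S,6R)-6-hydroxy-N-methoxy-N,4-dimethylcyclohex-3-ene-1-carboxamide
Conditions: MeNHOMe·HCl, AlMe3, CH2Cl2, −10 → 0 °C; aq. potassium sodium tartrate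
Reagents that add atoms: N,O-dimethylhydroxylamine hydrochloride, CNOC.Cl
Why: Aluminium-amide transamidation of a β-hydroxy acyl oxazolidinone (Weinreb amide formation) attacks the exocyclic carbonyl only, helped by the aluminium alkoxide of the free hydroxyl, and releases the auxiliary.

Step 6
Reactants: 9 (1S,6R)-6-hydroxy-N-methoxy-N,4-dimethylcyclohex-3-ene-1-carboxamide
Product: 10 (1S,6R)-N-methoxy-N,4-dimethyl-6-(triethylsilyloxy)cyclohex-3-ene-1-carboxamide
Conditions: Et3SiCl, imidazole, CH2Cl2, 0 °C → rt
Reagents that add atoms: chlorotriethylsilane, CC[Si](Cl)(CC)CC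
Why: Routine silylation of the secondary alcohol, chosen so that no acyl group on C1 is exposed to the organomagnesium reagent and the amide base of the next two steps.

Step 7
Reactants: 10 (1S,6R)-N-methoxy-N,4-dimethyl-6-(triethylsilyloxy)cyclohex-3-ene-1-carboxamide
Product: 11 1-[(1S,6R)-4-methyl-6-(triethylsilyloxy)cyclohex-3-en-1-yl]ethan-1-one
Conditions: MeMgBr, THF, 0 °C; aq. NH4Cl
Reagents that add atoms: methylmagnesium bromide, C[Mg]Br
Why: Weinreb ketone synthesis, in which the chelated tetrahedral intermediate survives until work-up so that only one methyl group is added.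

Step 8
Reactants: 11 1-[(1S,6R)-4-methyl-6-(triethylsilyloxy)cyclohex-3-en-1-yl]ethan-1-one
Product: 13 1-[(1S,6R)-6-hydroxy-4-methylcyclohex-3-en-1-yl]ethenyl trifluoromethanesulfonate, via silyl ether triflate 12 (not isolated)
Conditions: KN(SiMe3)2, THF, −78 °C; N-(5-chloropyridin-2-yl)bis(trifluoromethanesulfonimide), −78 °C; then 1 M HCl, THF, 0 °C
Reagents that add atoms: N-(5-chloropyridin-2-yl)bis(trifluoromethanesulfonimide), O=S(=O)(N(c1ccc(Cl)cn1)S(=O)(=O)C(F)(F)F)C(F)(F)F
Why: Enol triflate formation by kinetic deprotonation on the methyl side (the hindered C6 methine is not touched, so C6 keeps its configuration) and O-sulfonylation by the N-aryl triflimide, followed by acid cleavage of the labile triethylsilyl ether, to which alkenyl triflates are stable.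

Step 9
Reactants: 13 1-[(1S,6R)-6-hydroxy-4-methylcyclohex-3-en-1-yl]ethenyl trifluoromethanesulfonate
Product: 14 (1R,6S)-3-methyl-6-[1-(trifluoromethanesulfonyloxy)ethenyl]cyclohex-3-en-1-yl acetate
Conditions: Ac2O, pyridine, DMAP (cat.), CH2Cl2, 0 °C → rt
Reagents that add atoms: acetic anhydride, CC(=O)OC(C)=O
Why: Nucleophile-catalysed acetylation of the secondary alcohol, placed after the strongly basic steps so that the C1 acetate of the target never meets an enolate.

Step 10
Reactants: 15 L-aspartic acid 4-tert-butyl ester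
Product: 16 (2S)-2-bromo-4-tert-butoxy-4-oxobutanoic acid
Conditions: NaNO2, KBr, 1 M H2SO4 (aq), −5 → 0 °C
Reagents that add atoms: potassium bromide, [K+].[Br-]
Why: Diazotisation of the α-amino acid in the presence of bromide runs through the α-lactone (two inversions), so the future C10 keeps the S configuration with net retention.

Step 11
Reactants: 16 (2S)-2-bromo-4-tert-butoxy-4-oxobutanoic acid
Product: 17 4-tert-butyl 1-methyl (2S)-2-bromobutanedioate
Conditions: Me3SiCHN2, toluene/MeOH, 0 °C
Reagents that add atoms: (trimethylsilyl)diazomethane, C[Si](C)(C)C=[N+]=[N-]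
Why: Base-free methyl ester formation with the diazoalkane avoids both loss of HBr to the fumarate and epimerisation of the α-bromo centre.

Step 12
Reactants: 17 4-tert-butyl 1-methyl (2S)-2-bromobutanedioate
Product: 19 (4S)-4-bromo-5,5-dimethyloxolan-2-one, via hydroxy tert-butyl ester 18 (not isolated)
Conditions: MeMgBr, CeCl3, THF, −78 → −40 °C; then CF3CO2H, CH2Cl2, 0 °C → rt
Reagents that add atoms: methylmagnesium bromide, C[Mg]Br
Why: Twofold addition of the weakly basic methylcerium reagent (Grignard-type ester addition) occurs at the activated α-bromo methyl ester and not at the hindered tert-butyl ester, and acid then cleaves the tert-butyl ester and closes the γ-lactone without touching C10.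

Step 13
Reactants: 19 (4S)-4-bromo-5,5-dimethyloxolan-2-one
Product: 20 (4S)-4-bromo-5,5-dimethyloxolan-2-ol (both anomers)
Conditions: iBu2AlH, CH2Cl2, −78 °C; aq. potassium sodium tartrate
Reagents that add atoms: none
Why: Partial reduction of a lactone with one equivalent of iBu2AlH at −78 °C stops at the lactol because the aluminium hemiacetal is stable until work-up.

Step 14
Reactants: 14 (1R,6S)-3-methyl-6-[1-(trifluoromethanesulfonyloxy)ethenyl]cyclohex-3-en-1-yl acetate; 20 (4S)-4-bromo-5,5-dimethyloxolan-2-ol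
Product: 21 (1R,6R)-6-[(3S,5S)-5-bromo-3,6-dihydroxy-6-methylhept-1-en-2-yl]-3-methylcyclohex-3-en-1-yl acetate
Conditions: CrCl2, (R)-N-[2-(4-isopropyl-4,5-dihydro-1,3-oxazol-2-yl)-6-methylphenyl]methanesulfonamide, Et3N, NiCl2 (cat.), THF, rt
Reagents that add atoms: none
Why: Nozaki–Hiyama–Kishi coupling, in which nickel inserts into the alkenyl triflate, the alkenyl group passes to chromium and adds chemoselectively to the open hydroxy-aldehyde form of the lactol in the presence of acetate, secondary bromide and free hydroxyl, while the chiral sulfonamide bound to chromium directs the addition to the Re face of C8 (8S).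

Step 15
Reactants: 21 (1R,6R)-6-[(3S,5S)-5-bromo-3,6-dihydroxy-6-methylhept-1-en-2-yl]-3-methylcyclohex-3-en-1-yl acetate
Product: 22 (1R,6R)-6-[(3S,5S)-5-bromo-3-(tert-butyldimethylsilyloxy)-6-hydroxy-6-methylhept-1-en-2-yl]-3-methylcyclohex-3-en-1-yl acetate
Conditions: t-BuMe2SiCl, imidazole, DMF, rt
Reagents that add atoms: tert-butyl(chloro)dimethylsilane, CC(C)(C)[Si](C)(C)Cl
Why: Silylation with the silyl chloride and imidazole takes the secondary allylic C8 hydroxyl and leaves the hindered tertiary C11 hydroxyl, the nucleophile of the next step, free.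

Step 16
Reactants: 22 (1R,6R)-6-[(3S,5S)-5-bromo-3-(tert-butyldimethylsilyloxy)-6-hydroxy-6-methylhept-1-en-2-yl]-3-methylcyclohex-3-en-1-yl acetate
Product: 23 (1R,6S)-6-[(2S,3S,5S)-5-bromo-3-(tert-butyldimethylsilyloxy)-2,6,6-trimethyloxan-2-yl]-3-methylcyclohex-3-en-1-yl acetate
Conditions: trans-N,N'-bis(3,5-di-tert-butylsalicylidene)-1,2-cyclohexanediaminocobalt [Co(salen) complex of divalent cobalt] (5 mol %, enantiomer matched to the substrate), N-fluoro-2,4,6-trimethylpyridinium triflate, PhSiH3, PhCF3, 0 °C
Reagents that add atoms: none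
Why: The N-fluoropyridinium salt oxidises the cobalt complex and the silane turns the resulting cobalt fluoride into a trivalent cobalt hydride, which transfers a hydrogen atom to the terminal CH2 of the C7 methylidene; the tertiary C7 radical is then oxidised through an alkylcobalt species to a cation equivalent that the C11 hydroxyl captures, and collidine takes up the proton. The closest known reaction type is the Co(salen)/N-fluoropyridinium/silane hydrogen-atom-transfer hydroalkoxylation of unactivated 1,1-disubstituted alkenols to cyclic ethers (radical–polar crossover). Ring B closes in the 6-exo-trig mode at the more substituted alkene carbon, so the C7 methyl group and the C7–O bond arise together. C7 is set in a chair-like transition state in which ring A is equatorial to avoid the axial C11 methyl, C8–H is aligned with the electron-poor C7 orbital and C8–O lies gauche to the incoming oxygen, an arrangement that places C10–Br equatorial and gives 7S, and the enantiopure salen ligand can reinforce this face. The step needs chemoselectivity for the 1,1-disubstituted alkene over the trisubstituted ring A alkene, which the unhindered terminal CH2 and the slower reaction of the ring alkene with the bulky cobalt hydride should provide, and it needs ether formation to outrun epoxide closure and a 1,2-hydride shift, for which C8–O is silylated and the hydroxyl is held in reach of C7 for a six-membered closure. The secondary bromide and the acetate should be inert under these near-neutral conditions.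

Step 17
Reactants: 23 (1R,6S)-6-[(2S,3S,5S)-5-bromo-3-(tert-butyldimethylsilyloxy)-2,6,6-trimethyloxan-2-yl]-3-methylcyclohex-3-en-1-yl acetate
Product: 24 (1R,3R,4S,6S)-6-[(2S,3S,5S)-5-bromo-3-(tert-butyldimethylsilyloxy)-2,6,6-trimethyloxan-2-yl]-3,4-dihydroxy-3-methylcyclohexyl acetate
Conditions: OsO4 (cat.), NMO, acetone/H2O, rt
Reagents that add atoms: osmium tetroxide (catalytic oxygen carrier), O=[Os](=O)(=O)=O; 4-methylmorpholine N-oxide, C[N+]1([O-])CCOCC1; water, O
Why: Catalytic syn-dihydroxylation (Upjohn conditions) should take place on the face of the C3=C4 bond opposite to the axial C1 acetate and the C6 substituent, which sets C3 (R) and C4 (S) with both hydroxyls on the upper face.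

Step 18
Reactants: 24 (1R,3R,4S,6S)-6-[(2S,3S,5S)-5-bromo-3-(tert-butyldimethylsilyloxy)-2,6,6-trimethyloxan-2-yl]-3,4-dihydroxy-3-methylcyclohexyl acetate
Product: 26 3,4-cyclic sulfate of 24, via cyclic sulfite 25 (not isolated)
Conditions: SOCl2, Et3N, CH2Cl2, 0 °C; then RuCl3 (cat.), NaIO4, MeCN/H2O, 0 °C
Reagents that add atoms: thionyl chloride, O=S(Cl)Cl; sodium periodate, [Na+].[O-]I(=O)(=O)=O
Why: Two-stage cyclic sulfate synthesis in which the cis-diol is tied up as the sulfite and RuO4 generated from RuCl3 and periodate oxidises sulfur only, with no change at carbon (ring B has no C–H next to its ether oxygen).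

Step 19
Reactants: 26 3,4-cyclic sulfate of 24
Product: 28 (1R,3R,4R,6S)-4-bromo-6-[(2S,3S,5S)-5-bromo-3-(tert-butyldimethylsilyloxy)-2,6,6-trimethyloxan-2-yl]-3-hydroxy-3-methylcyclohexyl acetate, via lithium sulfate monoester 27 (not isolated)
Conditions: LiBr, THF, rt → 50 °C; then H2SO4 (cat.), H2O (1 equiv), THF, rt
Reagents that add atoms: lithium bromide, [Li+].[Br-]
Why: Nucleophilic opening of a cyclic sulfate, in which bromide attacks the secondary C4 from the lower face with inversion (4R) and not the tertiary C3, after which acid cleaves the remaining sulfate monoester to the tertiary alcohol with C3 unchanged.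

Step 20
Reactants: 28 (1R,3R,4R,6S)-4-bromo-6-[(2S,3S,5S)-5-bromo-3-(tert-butyldimethylsilyloxy)-2,6,6-trimethyloxan-2-yl]-3-hydroxy-3-methylcyclohexyl acetate
Product: 30 (1R,3R,4R,6S)-4-bromo-6-[(2S,3S,5S)-5-bromo-3-(tert-butyldimethylsilyloxy)-2,6,6-trimethyloxan-2-yl]-3-chloro-3-methylcyclohexyl acetate, via chlorosulfite 29 (not isolated)
Conditions: SOCl2, CH2Cl2, −20 → 0 °C
Reagents that add atoms: thionyl chloride, O=S(Cl)Cl
Why: Chlorodehydroxylation through the chlorosulfite (internal return of chloride) with anchimeric assistance, since the trans C4 bromine, backed by the axial C1 acetate, occupies the lower face of C3 as the leaving group departs and chloride is therefore returned on the upper face, that is with retention (3R).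

Step 21
Reactants: 30 (1R,3R,4R,6S)-4-bromo-6-[(2S,3S,5S)-5-bromo-3-(tert-butyldimethylsilyloxy)-2,6,6-trimethyloxan-2-yl]-3-chloro-3-methylcyclohexyl acetate
Product: 31 (1R,3R,4R,6S)-4-bromo-6-[(2S,3S,5S)-5-bromo-3-hydroxy-2,6,6-trimethyloxan-2-yl]-3-chloro-3-methylcyclohexyl acetate (target, CNP0251357.1)
Conditions: HF·pyridine, pyridine, THF, 0 °C → rt
Reagents that add atoms: none
Why: Fluoride-mediated cleavage of the silyl ether under buffered, non-basic conditions frees the C8 hydroxyl and leaves the acetate, the tertiary chloride and both bromides in place.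

Compound list

1 | (S)-4-benzyloxazolidin-2-one | O=C1OC[C@H](Cc2ccccc2)N1 | starting material
2 | pent-4-enoyl chloride | C=CCCC(=O)Cl | starting material
3 | (S)-4-benzyl-3-(pent-4-enoyl)oxazolidin-2-one | O=C1OC[C@H](Cc2ccccc2)N1C(=O)CCC=C | intermediate
4 | 3-methylbut-3-en-1-ol | CC(=C)CCO | starting material
5 | 3-methylbut-3-enal | CC(=C)CC=O | intermediate
6 | Z-dibutylboron enolate of 3 (formed in the flask) | C=CC/C=C(\OB(CCCC)CCCC)N1C(=O)OC[C@@H]1Cc1ccccc1 | intermediate
7 | (S)-4-benzyl-3-[(2S,3R)-3-hydroxy-5-methyl-2-(prop-2-en-1-yl)hex-5-enoyl]oxazolidin-2-one | O=C1OC[C@H](Cc2ccccc2)N1C(=O)[C@@H](CC=C)[C@H](O)CC(C)=C | intermediate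
8 | (S)-4-benzyl-3-[(1S,6R)-6-hydroxy-4-methylcyclohex-3-ene-1-carbonyl]oxazolidin-2-one | O=C1OC[C@H](Cc2ccccc2)N1C(=O)[C@H]3CC=C(C)C[C@H]3O | intermediate
9 | (1S,6R)-6-hydroxy-N-methoxy-N,4-dimethylcyclohex-3-ene-1-carboxamide | CON(C)C(=O)[C@H]1CC=C(C)C[C@H]1O | intermediate
10 | (1S,6R)-N-methoxy-N,4-dimethyl-6-(triethylsilyloxy)cyclohex-3-ene-1-carboxamide | CON(C)C(=O)[C@H]1CC=C(C)C[C@H]1O[Si](CC)(CC)CC | intermediate
11 | 1-[(1S,6R)-4-methyl-6-(triethylsilyloxy)cyclohex-3-en-1-yl]ethan-1-one | CC(=O)[C@H]1CC=C(C)C[C@H]1O[Si](CC)(CC)CC | intermediate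
12 | 1-[(1S,6R)-4-methyl-6-(triethylsilyloxy)cyclohex-3-en-1-yl]ethenyl trifluoromethanesulfonate (formed in the flask) | C=C(OS(=O)(=O)C(F)(F)F)[C@H]1CC=C(C)C[C@H]1O[Si](CC)(CC)CC | intermediate
13 | 1-[(1S,6R)-6-hydroxy-4-methylcyclohex-3-en-1-yl]ethenyl trifluoromethanesulfonate | C=C(OS(=O)(=O)C(F)(F)F)[C@H]1CC=C(C)C[C@H]1O | intermediate
14 | (1R,6S)-3-methyl-6-[1-(trifluoromethanesulfonyloxy)ethenyl]cyclohex-3-en-1-yl acetate | C=C(OS(=O)(=O)C(F)(F)F)[C@H]1CC=C(C)C[C@H]1OC(C)=O | intermediate
15 | L-aspartic acid 4-tert-butyl ester | N[C@@H](CC(=O)OC(C)(C)C)C(=O)O | starting material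
16 | (2S)-2-bromo-4-tert-butoxy-4-oxobutanoic acid | Br[C@@H](CC(=O)OC(C)(C)C)C(=O)O | intermediate
17 | 4-tert-butyl 1-methyl (2S)-2-bromobutanedioate | COC(=O)[C@@H](Br)CC(=O)OC(C)(C)C | intermediate
18 | tert-butyl (3S)-3-bromo-4-hydroxy-4-methylpentanoate (formed in the flask) | CC(C)(O)[C@@H](Br)CC(=O)OC(C)(C)C | intermediate
19 | (4S)-4-bromo-5,5-dimethyloxolan-2-one | CC1(C)OC(=O)C[C@@H]1Br | intermediate
20 | (4S)-4-bromo-5,5-dimethyloxolan-2-ol (both anomers) | CC1(C)OC(O)C[C@@H]1Br | intermediate
21 | (1R,6R)-6-[(3S,5S)-5-bromo-3,6-dihydroxy-6-methylhept-1-en-2-yl]-3-methylcyclohex-3-en-1-yl acetate | CC(=O)O[C@@H]1CC(C)=CC[C@@H]1C(=C)[C@@H](O)C[C@H](Br)C(C)(C)O | intermediate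
22 | (1R,6R)-6-[(3S,5S)-5-bromo-3-(tert-butyldimethylsilyloxy)-6-hydroxy-6-methylhept-1-en-2-yl]-3-methylcyclohex-3-en-1-yl acetate (key-step precursor) | CC(=O)O[C@@H]1CC(C)=CC[C@@H]1C(=C)[C@@H](O[Si](C)(C)C(C)(C)C)C[C@H](Br)C(C)(C)O | intermediate
23 | (1R,6S)-6-[(2S,3S,5S)-5-bromo-3-(tert-butyldimethylsilyloxy)-2,6,6-trimethyloxan-2-yl]-3-methylcyclohex-3-en-1-yl acetate (key-step product) | CC(=O)O[C@@H]1CC(C)=CC[C@@H]1[C@]1(C)OC(C)(C)[C@@H](Br)C[C@@H]1O[Si](C)(C)C(C)(C)C | intermediate
24 | (1R,3R,4S,6S)-6-[(2S,3S,5S)-5-bromo-3-(tert-butyldimethylsilyloxy)-2,6,6-trimethyloxan-2-yl]-3,4-dihydroxy-3-methylcyclohexyl acetate | CC(=O)O[C@@H]1C[C@@](C)(O)[C@@H](O)C[C@@H]1[C@]1(C)OC(C)(C)[C@@H](Br)C[C@@H]1O[Si](C)(C)C(C)(C)C | intermediate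
25 | cyclic sulfite of 24 across O3 and O4, either configuration at sulfur (formed in the flask) | CC(=O)O[C@@H]1C[C@@]2(C)OS(=O)O[C@H]2C[C@@H]1[C@]1(C)OC(C)(C)[C@@H](Br)C[C@@H]1O[Si](C)(C)C(C)(C)C | intermediate
26 | cyclic sulfate of 24 across O3 and O4 | CC(=O)O[C@@H]1C[C@@]2(C)OS(=O)(=O)O[C@H]2C[C@@H]1[C@]1(C)OC(C)(C)[C@@H](Br)C[C@@H]1O[Si](C)(C)C(C)(C)C | intermediate
27 | lithium salt of the C3 sulfate monoester of 28 (formed in the flask) | CC(=O)O[C@@H]1C[C@@](C)(OS(=O)(=O)[O-])[C@H](Br)C[C@@H]1[C@]1(C)OC(C)(C)[C@@H](Br)C[C@@H]1O[Si](C)(C)C(C)(C)C.[Li+] | intermediate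
28 | (1R,3R,4R,6S)-4-bromo-6-[(2S,3S,5S)-5-bromo-3-(tert-butyldimethylsilyloxy)-2,6,6-trimethyloxan-2-yl]-3-hydroxy-3-methylcyclohexyl acetate | CC(=O)O[C@@H]1C[C@@](C)(O)[C@H](Br)C[C@@H]1[C@]1(C)OC(C)(C)[C@@H](Br)C[C@@H]1O[Si](C)(C)C(C)(C)C | intermediate
29 | C3 chlorosulfite of 28 (formed in the flask) | CC(=O)O[C@@H]1C[C@@](C)(OS(=O)Cl)[C@H](Br)C[C@@H]1[C@]1(C)OC(C)(C)[C@@H](Br)C[C@@H]1O[Si](C)(C)C(C)(C)C | intermediate
30 | (1R,3R,4R,6S)-4-bromo-6-[(2S,3S,5S)-5-bromo-3-(tert-butyldimethylsilyloxy)-2,6,6-trimethyloxan-2-yl]-3-chloro-3-methylcyclohexyl acetate | CC(=O)O[C@@H]1C[C@@](C)(Cl)[C@H](Br)C[C@@H]1[C@]1(C)OC(C)(C)[C@@H](Br)C[C@@H]1O[Si](C)(C)C(C)(C)C | intermediate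
31 | (1R,3R,4R,6S)-4-bromo-6-[(2S,3S,5S)-5-bromo-3-hydroxy-2,6,6-trimethyloxan-2-yl]-3-chloro-3-methylcyclohexyl acetate | CC(=O)O[C@@H]1C[C@@](C)(Cl)[C@H](Br)C[C@@H]1[C@]1(C)OC(C)(C)[C@@H](Br)C[C@@H]1O | target

Total: 21 steps. Longest linear sequence: 16 steps (steps 1, 3–9 and 14–21).

The three steps most likely to fail:

Step 16. The ring closure may show poor facial selectivity at C7, because closure through the alternative chair with axial bromine would give the C7 epimer. Hydrogen-atom transfer may also reach the ring A alkene, and a 1,2-hydride shift from C8 may compete with capture by the hydroxyl. Fallback: starting from 22, iodoetherification with N-iodosuccinimide and NaHCO3 in CH2Cl2 closes ring B by 6-exo attack of the C11 hydroxyl on the iodonium ion of the methylidene. This is a reversible electrophilic closure with a different stereo-determining step, and it gives the iodomethyl oxane F1. Selective radical reduction of its primary C–I bond with Bu3SnH and Et3B/air at low temperature, which leaves the secondary bromide, returns to 23.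

Step 20. The chlorosulfite may ionise without bromine participation, so that configuration at C3 is lost, or the cation may eliminate or be captured by the C1 acetate.

Step 19. Substitution at C4, a secondary carbon next to the fully substituted C3, may be slow, and elimination or attack at C3 may take over. Fallback: starting from 23, epoxidation with dimethyldioxirane in acetone on the same upper face gives the 3,4-epoxide F2. Li2NiBr4 in THF then opens it by bromide attack at the less substituted C4 with inversion, which returns to 28 and bypasses steps 17–19.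

Further compounds
F1 | step 16 | iodomethyl analogue of 23 (CH2I on C7 in place of the methyl group) | CC(=O)O[C@@H]1CC(C)=CC[C@@H]1[C@]1(CI)OC(C)(C)[C@@H](Br)C[C@@H]1O[Si](C)(C)C(C)(C)C
F2 | step 19 | 3,4-epoxide of 23 with oxygen on the upper face | CC(=O)O[C@@H]1C[C@@]2(C)O[C@H]2C[C@@H]1[C@]1(C)OC(C)(C)[C@@H](Br)C[C@@H]1O[Si](C)(C)C(C)(C)C
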